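**Remark on numbering.** Daucane-type locants are used throughout: ring A (cyclopentane) is C1–C5, with C1 the methyl-bearing quaternary fusion carbon, C4 the isopropyl carbinol and C5 the fusion CH; ring B (cycloheptene) is C1, C5, C6 (ester carbinol), C7, C8(CH3)=C9 and C10.

## The problem

Compound 19 is the (E)-p-coumarate of the trans-fused hydroazulene diol jaeschkeanadiol (14), in which ring A and ring B share the C1–C5 bond. Four contiguous stereocentres must be set: C1 (R), C5 (S), C4 (R) and C6 (S). In relative terms the C1 methyl is trans to H5, the C4 hydroxyl lies on the face of the C1 methyl (isopropyl on the face of H5), and the C6 oxygen stands anti to C1 along the C4–C5–C6 chain. C1 is quaternary and cannot be corrected afterwards, so it must be set absolutely and early. Once set it can steer bond formation at C5, and C5 in turn can control C6 (through a closed aldol transition state) and C4 (attack anti to the C5 substituent). The fragile elements are the tertiary C4 hydroxyl in a 1,3-relationship to the C6 oxygen, the trisubstituted C8=C9 alkene, and the coumarate with its free phenol and base-labile conjugated ester; the acyl group therefore goes on last. The enabling feature is that C1, C5 and C6 are contiguous with C4 next to C5. If C4 is the carbonyl of a cyclopentanone, C1 is its β-carbon, C5 its α-carbon and C6 an aldol carbinol. The arms left on C1 (C10–C9) and C6 (C7–C8) can end in alkenes that are later joined as C8=C9.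

## Retrosynthesis

**Ester C6–O–acyl.** The coumarate of 19 is cut first, giving diol 14 and the O-silylated acid 17, with the silyl ester 18 as the penultimate compound. Acylating last keeps the Michael acceptor and the phenol away from organometallic and metathesis steps. Only the secondary C6 hydroxyl of 14 can be acylated under carbodiimide conditions, so the tertiary C4 hydroxyl needs no protection. The forward reaction must not break the C6–O bond.

**Ring B at C8=C9.** Diol 14 comes from its 6-O-triethylsilyl ether 13, and 13 is opened across the C8=C9 double bond to diene 12. This alkene is the only functional group in the carbocyclic part of ring B, and cutting it leaves an allyl group on C1 and a 2-methylallyl unit on C7. A cut at C6–C7 or C1–C10 would demand a new stereocentre or a quaternary centre at ring closure; here the closure touches no stereocentre. Because the two arms are trans on ring A, the trans fusion is fixed before the ring closes. The forward metathesis must join a monosubstituted and a 1,1-disubstituted alkene into a seven-membered ring.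

**C4–isopropyl bond.** Carbinol 12 is cut between C4 and isopropyl to ketone 10 and isopropylmagnesium chloride (11). Ketone 10 is the triethylsilyl ether of aldol 9; the ether blocks retro-aldol and alkoxide chemistry during the addition. The addition is placed before ring closure because in the monocycle the branched C5 side chain shields one face of the carbonyl. The forward reaction needs a weakly basic isopropyl donor that attacks anti to that side chain, which places the hydroxyl cis to it as required.

**C1–CH3 and C5–C6 (key cut).** Aldol 9 is divided into three pieces: enone 4, trimethylaluminium (7) and aldehyde 6, joined through the aluminium enolate 8. This removes three stereocentres and two skeletal bonds at once and leads to achiral, two-step-accessible components. Absolute configuration comes from a chiral copper catalyst, not from a chiral starting material. The forward reaction must deliver methyl to one enantioface of 4. The enolate must then add to an enolisable aldehyde through a closed transition state (anti C5/C6), on the face of the ring that carries the C1 methyl and not the allyl group. This last bias is the modest one. It is not backed by later equilibration, since inverting C5 alone would turn the anti into the syn aldol. It rests instead on kinetic preference, on chromatographic removal of minor isomers at 9 or 10, and on a tighter boron-enolate variant held in reserve.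

**Building blocks.** Enone 4 is cut at the ring–allyl bond to 3-ethoxycyclopent-2-en-1-one (1) and allylmagnesium bromide (2), through carbinol 3, which is not isolated. Aldehyde 6 comes from alcohol 5 by oxidation. Acid 17 comes from p-coumaric acid (15) through the bis-silylated compound 16. All of 1, 2, 5, 7, 11 and 15 are commercial.

## Roads not taken

**Alternative 1:** Ring B would be cut at C6–C7 and C1–C10 and assembled from the chromium methoxy(cyclopentenyl)carbene A1 and isoprene A2.
- **Forward step:** cyclopropanation of the 1,1-disubstituted alkene of A2, then Cope rearrangement of the cis-divinylcyclopropane, giving the bicyclic methyl enol ether A3.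
- **Merits:** the seven-membered ring, the C8 methyl, the C8=C9 alkene and the quaternary C1 all arise in one convergent operation, with no separate ring closure. In this respect it is better than the chosen plan.
- **Weak points:**
  - A1 needs a stoichiometric chromium complex and an enantioenriched C4 tertiary carbinol made beforehand.
  - The Cope step must create a quaternary centre from a fully substituted alkene terminus.
  - Site selectivity on A2 and face selectivity at C1, which depends on a 1,3-related C4 centre, are both uncertain.
  - A3 still lacks C5 and C6. Enol ether hydrolysis, protonation at C5 and ketone reduction would follow, on a β-silyloxy ketone prone to elimination. A tertiary silyl ether then has to be removed.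
- **Comparison:** the chosen plan sets three stereocentres in its key step under catalyst control, forms C6 at the alcohol oxidation level, and uses no stoichiometric transition metal.

**Alternative 2:** The C1–C5 bond would be formed by a 1,2-shift in the cis-decalin triol monomesylate A4.
- **Forward step:** the C6 alkoxide drives migration of C1 from C6 to C5 with loss of mesylate, giving the trans-fused hydroxy ketone A5.
- **Merits:** the shift is stereospecific (inversion at C5, retention in the migrating C1), so the trans fusion and C5 are guaranteed by the precursor. This is more secure than the face selectivity at C5 in the chosen plan.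
- **Weak points:**
  - A4 carries four stereocentres, including a quaternary fusion carbon and an all-cis oxygen triad, and would take many steps to build.
  - The C4 hydroxyl also flanks the mesylate, and its C4–C3 bond is equally antiperiplanar, so a competing ring contraction to an acylcyclopentane is possible.
  - A5 still needs C6 reduced with hydride delivered from the face of the C4 hydroxyl.
- **Comparison:** against the higher certainty at C5, the chosen plan offers a key step two operations from commercial materials, catalytic absolute control, and C6 formed directly in the right configuration.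

**Alternative 3:** The C6–C7 bond would be formed by [2,3]-Wittig ring expansion of the cyclopentane-fused stannyl tetrahydropyran A6.
- **Forward step:** tin–lithium exchange at C6, then a sigmatropic shift that breaks the temporary C9–O bond and gives 4-O-triethylsilyl jaeschkeanadiol A7.
- **Merits:** ring B, the C8=C9 alkene and the C6 carbinol (by inversion at the metallated carbon) arise together. A7 is only an acylation with 17 and a desilylation away from 19, a shorter endgame than the chosen plan has.
- **Weak points:**
  - A6 has five stereocentres, two of which (C6 and C9) exist only to be consumed.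
  - The shift must pass through a strained bicyclic transition state that delivers a cis alkene in the new ring, in competition with the [1,2]-shift.
  - Stoichiometric tin is required.
- **Comparison:** the chosen plan offers a far shorter front end and no sacrificial stereocentres, at the price of four more operations after its key step.

Key step: step 3

**Assumption.** The sense of induction of the copper–phosphoramidite catalyst on a five-ring enone is taken to follow its behaviour with 3-substituted cyclohexenones. The ligand antipode is therefore defined by the result required: methyl delivery to the Si face of the β-carbon of 4.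

## Route

Step 1
Reactants: 1 3-ethoxycyclopent-2-en-1-one; 2 allylmagnesium bromide
Product: 4 3-(prop-2-en-1-yl)cyclopent-2-en-1-one, via 3-ethoxy-1-(prop-2-en-1-yl)cyclopent-2-en-1-ol 3 (not isolated)
Conditions: 2 (1.2 equiv), THF, −78 to 0 °C; then 1 M HCl (aq), 0 °C, 20 min
Reagents that add atoms: water, O
Why: Stork–Danheiser sequence: 1,2-addition of the Grignard reagent to the vinylogous ester, then acid-induced hydrolysis and loss of ethanol transpose the carbonyl; brief cold acid keeps the allyl alkene out of conjugation.

Step 2
Reactants: 5 3-methylbut-3-en-1-ol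
Product: 6 3-methylbut-3-enal
Conditions: Dess–Martin periodinane (1.1 equiv), NaHCO3, CH2Cl2, 0 °C to rt; filtered, concentrated cold, used at once as a solution
Reagents that add atoms: none
Why: Dess–Martin oxidation under buffered, non-aqueous conditions should give the β,γ-unsaturated aldehyde without migration of the alkene into conjugation; immediate use limits isomerisation and evaporation losses.

Step 3
Reactants: 4 3-(prop-2-en-1-yl)cyclopent-2-en-1-one; 7 trimethylaluminium; 6 3-methylbut-3-enal
Product: 9 (2S,3R)-2-[(1S)-1-hydroxy-3-methylbut-3-en-1-yl]-3-methyl-3-(prop-2-en-1-yl)cyclopentan-1-one, via dimethylaluminium enolate 8 (not isolated)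
Conditions: 7 (1.2 equiv), Cu(OTf)2 (2 mol %), BINOL-derived N,N-bis(1-phenylethyl)phosphoramidite (4 mol %), Et2O, −30 °C; then 6 (2 equiv), −78 to −40 °C; aq. potassium sodium tartrate
Reagents that add atoms: none
Why: Trimethylaluminium reduces Cu(OTf)2 to a monovalent copper–phosphoramidite methyl species that binds the enone, adds at the β-carbon and eliminates reductively to form C1–CH3, releasing the dimethylaluminium enolate 8 with its double bond fixed between C4 and C5; aldehyde 6 then coordinates to the Lewis-acidic aluminium and is attacked through a six-membered chair transition state, forming C5–C6. The closest known reaction type is the copper-catalysed asymmetric conjugate addition of trialkylaluminium reagents to 3-substituted cyclic enones with aldol trapping of the aluminium enolate. No ring is closed. C1 is set by the chiral ligand, which directs methyl to the Si face of the β-carbon (R). C6 is set relative to C5 by the closed transition state: the ring-locked E-enolate places the aldehyde substituent equatorial and should give the anti aldol. C5 is set relative to C1 by approach of the aldehyde on the enolate face bearing methyl and not the larger allyl group, which puts the new side chain trans to allyl. The step needs 1,4- over 1,2-addition (copper catalysis in ether), addition in preference to proton transfer from the enolisable aldehyde (weakly basic aluminium enolate, low temperature) and face selectivity at C5, the least secure element, for which separation of minor isomers at 9 or 10 is foreseen.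

Step 4
Reactants: 9 (2S,3R)-2-[(1S)-1-hydroxy-3-methylbut-3-en-1-yl]-3-methyl-3-(prop-2-en-1-yl)cyclopentan-1-one
Product: 10 (2S,3R)-3-methyl-2-[(1S)-3-methyl-1-[(triethylsilyl)oxy]but-3-en-1-yl]-3-(prop-2-en-1-yl)cyclopentan-1-one
Conditions: Et3SiOTf (1.2 equiv), 2,6-lutidine, CH2Cl2, −78 °C
Reagents that add atoms: triethylsilyl trifluoromethanesulfonate, CC[Si](CC)(CC)OS(=O)(=O)C(F)(F)F
Why: O-silylation of a β-hydroxy ketone with a silyl triflate and a hindered base is fast at low temperature and should not cause retro-aldol cleavage or epimerisation at C5; the ether blocks alkoxide chemistry in the next step.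

Step 5
Reactants: 10 (2S,3R)-3-methyl-2-[(1S)-3-methyl-1-[(triethylsilyl)oxy]but-3-en-1-yl]-3-(prop-2-en-1-yl)cyclopentan-1-one; 11 isopropylmagnesium chloride
Product: 12 (1R,2S,3R)-3-methyl-2-[(1S)-3-methyl-1-[(triethylsilyl)oxy]but-3-en-1-yl]-1-(propan-2-yl)-3-(prop-2-en-1-yl)cyclopentan-1-ol
Conditions: anhydrous CeCl3 (2 equiv), 11 (2 equiv), THF, −78 °C; then 10, −78 to 0 °C; water
Reagents that add atoms: none
Why: Organocerium addition: the oxophilic, weakly basic isopropylcerium reagent should add to the hindered ketone without enolisation, β-hydride reduction or β-elimination of the silyloxy group. It approaches C4 on the face of H5, anti to the branched C5 side chain, so isopropyl ends trans and the hydroxyl cis to that chain (4R).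

Step 6
Reactants: 12 (1R,2S,3R)-3-methyl-2-[(1S)-3-methyl-1-[(triethylsilyl)oxy]but-3-en-1-yl]-1-(propan-2-yl)-3-(prop-2-en-1-yl)cyclopentan-1-ol
Product: 13 (3R,3aS,4S,8aR)-6,8a-dimethyl-3-(propan-2-yl)-4-[(triethylsilyl)oxy]-1,2,3,3a,4,5,8,8a-octahydroazulen-3-ol
Conditions: second-generation Grubbs catalyst (5 mol %), CH2Cl2 (5 mM), 40 °C
Reagents that add atoms: none
Why: Ring-closing olefin metathesis: the catalyst loads on the monosubstituted allyl alkene and closes onto the 1,1-disubstituted alkene, giving ring B with the trisubstituted C8=C9 bond and releasing ethylene. The arms are trans on ring A, so the trans fusion is carried over and no stereocentre is touched.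

Step 7
Reactants: 13 (3R,3aS,4S,8aR)-6,8a-dimethyl-3-(propan-2-yl)-4-[(triethylsilyl)oxy]-1,2,3,3a,4,5,8,8a-octahydroazulen-3-ol
Product: 14 (3R,3aS,4S,8aR)-6,8a-dimethyl-3-(propan-2-yl)-1,2,3,3a,4,5,8,8a-octahydroazulene-3,4-diol (jaeschkeanadiol)
Conditions: HF·pyridine, pyridine, THF, 0 °C to rt
Reagents that add atoms: none
Why: Fluoride-induced cleavage of the Si–O bond; pyridine-buffered HF should leave the tertiary alcohol and the trisubstituted alkene untouched.

Step 8
Reactants: 15 (E)-4-hydroxycinnamic acid
Product: 17 (2E)-3-[4-[(tert-butyldimethylsilyl)oxy]phenyl]prop-2-enoic acid, via bis-silylated coumarate 16 (not isolated)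
Conditions: t-BuMe2SiCl (2.4 equiv), imidazole, DMF, rt; then AcOH–THF–H2O (3:1:1), rt
Reagents that add atoms: tert-butyldimethylsilyl chloride, CC(C)(C)[Si](C)(C)Cl
Why: Both acidic hydroxyls are silylated, then the far more labile silyl ester is hydrolysed selectively; aryl silyl ethers tolerate dilute acetic acid and the E-alkene is not involved.

Step 9
Reactants: 14 jaeschkeanadiol; 17 (2E)-3-[4-[(tert-butyldimethylsilyl)oxy]phenyl]prop-2-enoic acid
Product: 18 (3R,3aS,4S,8aR)-3-hydroxy-6,8a-dimethyl-3-(propan-2-yl)-1,2,3,3a,4,5,8,8a-octahydroazulen-4-yl (2E)-3-[4-[(tert-butyldimethylsilyl)oxy]phenyl]prop-2-enoate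
Conditions: DCC (1.3 equiv), DMAP (0.3 equiv), CH2Cl2, 0 °C to rt
Reagents that add atoms: none
Why: Steglich esterification: the carbodiimide activates the acid and DMAP transfers the acyl group to the secondary C6 hydroxyl; the tertiary C4 hydroxyl should not react, and C6 keeps its configuration because its C–O bond is not broken.

Step 10
Reactants: 18 the silyl-protected coumarate
Product: 19 (3R,3aS,4S,8aR)-3-hydroxy-6,8a-dimethyl-3-(propan-2-yl)-1,2,3,3a,4,5,8,8a-octahydroazulen-4-yl (2E)-3-(4-hydroxyphenyl)prop-2-enoate
Conditions: Bu4NF, AcOH (1:1), THF, 0 °C
Reagents that add atoms: none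
Why: Fluoride cleavage of the aryl silyl ether is fast because phenoxide leaves silicon readily; acetic acid buffers the medium so the cinnamate ester and the tertiary alcohol should be left alone.

## Compound list

1 | 3-ethoxycyclopent-2-en-1-one | CCOC1=CC(=O)CC1 | starting material
2 | allylmagnesium bromide | C=CC[Mg]Br | starting material
3 | 3-ethoxy-1-(prop-2-en-1-yl)cyclopent-2-en-1-ol (racemic, not isolated) | C=CCC1(O)C=C(OCC)CC1 | intermediate
4 | 3-(prop-2-en-1-yl)cyclopent-2-en-1-one | C=CCC1=CC(=O)CC1 | intermediate
5 | 3-methylbut-3-en-1-ol | CC(=C)CCO | starting material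
6 | 3-methylbut-3-enal | CC(=C)CC=O | intermediate
7 | trimethylaluminium | C[Al](C)C | starting material
8 | dimethylaluminium (3R)-3-methyl-3-(prop-2-en-1-yl)cyclopent-1-en-1-olate (not isolated) | C=CC[C@@]1(C)CCC(O[Al](C)C)=C1 | intermediate
9 | (2S,3R)-2-[(1S)-1-hydroxy-3-methylbut-3-en-1-yl]-3-methyl-3-(prop-2-en-1-yl)cyclopentan-1-one | C=CC[C@@]1(C)CCC(=O)[C@@H]1[C@@H](O)CC(C)=C | intermediate
10 | (2S,3R)-3-methyl-2-[(1S)-3-methyl-1-[(triethylsilyl)oxy]but-3-en-1-yl]-3-(prop-2-en-1-yl)cyclopentan-1-one | C=CC[C@@]1(C)CCC(=O)[C@@H]1[C@@H](O[Si](CC)(CC)CC)CC(C)=C | intermediate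
11 | isopropylmagnesium chloride | CC(C)[Mg]Cl | starting material
12 | (1R,2S,3R)-3-methyl-2-[(1S)-3-methyl-1-[(triethylsilyl)oxy]but-3-en-1-yl]-1-(propan-2-yl)-3-(prop-2-en-1-yl)cyclopentan-1-ol | C=CC[C@@]1(C)CC[C@@](O)(C(C)C)[C@@H]1[C@@H](O[Si](CC)(CC)CC)CC(C)=C | intermediate
13 | (3R,3aS,4S,8aR)-6,8a-dimethyl-3-(propan-2-yl)-4-[(triethylsilyl)oxy]-1,2,3,3a,4,5,8,8a-octahydroazulen-3-ol | CC1=CC[C@@]2(C)CC[C@@](O)(C(C)C)[C@@H]2[C@@H](O[Si](CC)(CC)CC)C1 | intermediate
14 | jaeschkeanadiol, (3R,3aS,4S,8aR)-6,8a-dimethyl-3-(propan-2-yl)-1,2,3,3a,4,5,8,8a-octahydroazulene-3,4-diol | CC1=CC[C@@]2(C)CC[C@@](O)(C(C)C)[C@@H]2[C@@H](O)C1 | intermediate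
15 | (E)-4-hydroxycinnamic acid | OC(=O)/C=C/c1ccc(O)cc1 | starting material
16 | tert-butyldimethylsilyl (2E)-3-[4-[(tert-butyldimethylsilyl)oxy]phenyl]prop-2-enoate (not isolated) | CC(C)(C)[Si](C)(C)OC(=O)/C=C/c1ccc(O[Si](C)(C)C(C)(C)C)cc1 | intermediate
17 | (2E)-3-[4-[(tert-butyldimethylsilyl)oxy]phenyl]prop-2-enoic acid | OC(=O)/C=C/c1ccc(O[Si](C)(C)C(C)(C)C)cc1 | intermediate
18 | (3R,3aS,4S,8aR)-3-hydroxy-6,8a-dimethyl-3-(propan-2-yl)-1,2,3,3a,4,5,8,8a-octahydroazulen-4-yl (2E)-3-[4-[(tert-butyldimethylsilyl)oxy]phenyl]prop-2-enoate | CC1=CC[C@@]2(C)CC[C@@](O)(C(C)C)[C@@H]2[C@@H](OC(=O)/C=C/c2ccc(O[Si](C)(C)C(C)(C)C)cc2)C1 | intermediate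
19 | (3R,3aS,4S,8aR)-3-hydroxy-6,8a-dimethyl-3-(propan-2-yl)-1,2,3,3a,4,5,8,8a-octahydroazulen-4-yl (2E)-3-(4-hydroxyphenyl)prop-2-enoate | CC1=CC[C@@]2(C)CC[C@@](O)(C(C)C)[C@@H]2[C@@H](OC(=O)/C=C/c2ccc(O)cc2)C1 | target

## Step count and risk

Total steps: 10. Longest linear sequence: 8 steps (1, 3, 4, 5, 6, 7, 9, 10) from compound 1.

**Step 3 (key step).** The most likely failure is at the aldol stage.
- The enolate next to the new quaternary centre is hindered, so addition may be slow and proton transfer from the doubly activated α-position of 6 may compete.
- Discrimination between the methyl and allyl faces at C5 may be incomplete, since the two groups differ only beyond their first carbon.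
- Enantioface selection on a five-ring enone may also fall short of that on six-ring enones.

Fallback, setting out from 4 and 7 and returning at 9: after the same copper-catalysed addition, the enolate 8 is silylated in the flask with trimethylsilyl triflate. This gives the isolable enol ether trimethyl{[(3R)-3-methyl-3-(prop-2-en-1-yl)cyclopent-1-en-1-yl]oxy}silane F1. MeLi in THF at 0 °C then releases the lithium enolate, lithium (3R)-3-methyl-3-(prop-2-en-1-yl)cyclopent-1-en-1-olate F2. Cy2BCl at −78 °C converts it into the boron enolate dicyclohexyl{[(3R)-3-methyl-3-(prop-2-en-1-yl)cyclopent-1-en-1-yl]oxy}borane F3. This non-basic E-enolate adds to 6 through a short-bonded chair transition state, which should sharpen both the anti preference and the sensitivity to the groups on C1. Buffered work-up gives 9.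

**Step 5.** The secondary organometallic may enolise the hindered ketone or reduce it by β-hydride transfer, and face selectivity may erode if the allyl group on C1, which sits on the attacking face, interferes. Fallback, setting out from 10 and returning at 13: the order is changed and a smaller sp2 nucleophile is used.
- Ketone 10 is first closed with the second-generation Grubbs catalyst to the bicyclic ketone (3aS,4S,8aR)-6,8a-dimethyl-4-[(triethylsilyl)oxy]-2,3a,4,5,8,8a-hexahydroazulen-3(1H)-one F4.
- CH2=C(CH3)MgBr–CeCl3, which has no β-hydrogen to transfer, then adds to C4 from the face of H5, anti to the angular methyl. The product is (3S,3aS,4S,8aR)-6,8a-dimethyl-3-(prop-1-en-2-yl)-4-[(triethylsilyl)oxy]-1,2,3,3a,4,5,8,8a-octahydroazulen-3-ol F5.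
- Hydrogenation with RhCl(PPh3)3 and H2 saturates the 1,1-disubstituted alkene in preference to the trisubstituted ring alkene and gives 13.

**Step 6.** Closure of a trans-fused seven-membered ring onto a 1,1-disubstituted alkene may be slow. Intermolecular metathesis through the allyl group, or ruthenium hydride-induced alkene migration, could then take over. Fallback, setting out from 12 and returning at 13: the ring is closed by carbonyl coupling instead.
- Ozonolysis of both terminal alkenes (O3, CH2Cl2–MeOH, −78 °C; PPh3) gives the keto aldehyde 2-[(1R,2S,3R)-3-hydroxy-1-methyl-2-[(1S)-3-oxo-1-[(triethylsilyl)oxy]butyl]-3-(propan-2-yl)cyclopentyl]acetaldehyde F6. It may rest partly as a cyclic hemiketal through the C4 hydroxyl.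
- Intramolecular McMurry coupling with low-valent titanium (TiCl3(DME)1.5, Zn(Cu), DME, reflux, slow addition) joins C8 and C9 as the trisubstituted alkene and gives 13.

Further compounds

F1 | step 3 | trimethyl{[(3R)-3-methyl-3-(prop-2-en-1-yl)cyclopent-1-en-1-yl]oxy}silane | C=CC[C@@]1(C)CCC(O[Si](C)(C)C)=C1
F2 | step 3 | lithium (3R)-3-methyl-3-(prop-2-en-1-yl)cyclopent-1-en-1-olate | C=CC[C@@]1(C)CCC(O[Li])=C1
F3 | step 3 | dicyclohexyl{[(3R)-3-methyl-3-(prop-2-en-1-yl)cyclopent-1-en-1-yl]oxy}borane | C=CC[C@@]1(C)CCC(OB(C2CCCCC2)C2CCCCC2)=C1
F4 | step 5 | (3aS,4S,8aR)-6,8a-dimethyl-4-[(triethylsilyl)oxy]-2,3a,4,5,8,8a-hexahydroazulen-3(1H)-one | CC1=CC[C@@]2(C)CCC(=O)[C@@H]2[C@@H](O[Si](CC)(CC)CC)C1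
F5 | step 5 | (3S,3aS,4S,8aR)-6,8a-dimethyl-3-(prop-1-en-2-yl)-4-[(triethylsilyl)oxy]-1,2,3,3a,4,5,8,8a-octahydroazulen-3-ol | CC1=CC[C@@]2(C)CC[C@@](O)(C(C)=C)[C@@H]2[C@@H](O[Si](CC)(CC)CC)C1
F6 | step 6 | 2-[(1R,2S,3R)-3-hydroxy-1-methyl-2-[(1S)-3-oxo-1-[(triethylsilyl)oxy]butyl]-3-(propan-2-yl)cyclopentyl]acetaldehyde | O=CC[C@@]1(C)CC[C@@](O)(C(C)C)[C@@H]1[C@@H](O[Si](CC)(CC)CC)CC(C)=O
A1 | alternative 1 | pentacarbonyl{methoxy[(5R)-5-(tert-butyldimethylsilyloxy)-2-methyl-5-(propan-2-yl)cyclopent-1-en-1-yl]methylidene}chromium | COC(C1=C(C)CC[C@@]1(O[Si](C)(C)C(C)(C)C)C(C)C)=[Cr](=C=O)(=C=O)(=C=O)(=C=O)=C=O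
A2 | alternative 1 | isoprene | CC(=C)C=C
A3 | alternative 1 | 6-methoxy-4-(tert-butyldimethylsilyloxy)dauca-5,8-diene | CC1=CC[C@@]2(C)CC[C@@](O[Si](C)(C)C(C)(C)C)(C(C)C)C2=C(OC)C1
A4 | alternative 2 | cis-decalin triol monomesylate (C4 and C6 tertiary hydroxyls, C5 mesylate, all cis to the C1 methyl) | CC1=CC[C@@]2(C)CC[C@@](O)(C(C)C)[C@H](OS(C)(=O)=O)[C@@]2(O)C1
A5 | alternative 2 | trans-fused 4-hydroxydauc-8-en-6-one | CC1=CC[C@@]2(C)CC[C@@](O)(C(C)C)[C@@H]2C(=O)C1
A6 | alternative 3 | cyclopentane-fused 2-(tributylstannyl)-6-(prop-1-en-2-yl)tetrahydropyran, stannyl and isopropenyl trans, C4 triethylsilyl ether | CC(=C)[C@@H]1C[C@@]2(C)CC[C@@](O[Si](CC)(CC)CC)(C(C)C)[C@@H]2[C@H](O1)[Sn](CCCC)(CCCC)CCCC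
A7 | alternative 3 | 4-O-triethylsilyl jaeschkeanadiol | CC1=CC[C@@]2(C)CC[C@@](O[Si](CC)(CC)CC)(C(C)C)[C@@H]2[C@@H](O)C1
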